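# Proposed synthesis of CNP0168412.1, the stearate of (+)-lariciresinol, by a three-component palladium annulation around a malonate carbon

Compounds are numbered 1–21 in the order in which they first appear in the steps; the full list follows the steps. Ring atoms are O1, C2 (aryl), C3 (CH2O), C4 (arylmethyl), C5 (CH2).

Remark 1: which enantiomer of 1-phenylethylamine gives the less soluble salt with the wanted acid cannot be foreseen; the enantiomer of amine 15 is chosen so that the salt of this acid crystallises.

Remark 2: racemic compounds (9–14) are drawn as the enantiomer that is carried on. The change from 2R in 10 to 2S in 12 reflects a change of CIP priorities at C3, not of spatial arrangement.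

## Analysis of the target

Compound 21 is the stearic ester of the primary alcohol of (+)-lariciresinol (19). It has one tetrahydrofuran ring (O1, C2, C3, C4, C5) with a 4-hydroxy-3-methoxyphenyl group on C2, the stearoyloxymethyl group on C3, a 4-hydroxy-3-methoxybenzyl group on C4 and an unsubstituted CH2 at C5. The three stereocentres are contiguous, (2S,3R,4R): the aryl group on C2 and the CH2O group on C3 are trans, the CH2O group and the benzyl group on C4 are cis, so aryl and benzyl lie on opposite faces. The 2,3-trans relation is the thermodynamically preferred one and can be reached by equilibration. The 3,4-cis relation between two neighbouring carbon substituents is the less stable one and has to come from a kinetically controlled step. The sensitive groups are: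

- the two free guaiacyl phenols, which are oxidisable and compete for acylating agents;
- the C2–O1 bond, benzylic to a para-oxygenated arene, which is open to acid-induced ionisation (epimerisation at C2) and to hydrogenolysis;
- the fatty ester, which tolerates neither hydride reagents nor strong base once in place.

The difficulties are therefore the stereotriad on a flexible five-membered ring, the absolute configuration (the skeleton offers no chiral-pool handle), and the esterification of one hydroxyl group out of three. The plan rests on the position of C3. It is bonded to C2 (which carries O1 and an aryl group), to C4 (which carries the benzylic carbon) and to the only exocyclic carbon that can derive from a carboxyl group. A malonate carbon at C3 can thus be generated as a carbanion by addition of an alkoxide to an arylidene acceptor (O1–C2) and consumed by attack on an alkyne (C3–C4), while the metal that activates the alkyne delivers the second aryl group to the far alkyne carbon.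

## Retrosynthetic reasoning

**21 ⇒ 19 + 20.** The ester C–O bond is cut last. A stearate would not survive the hydride reduction or the basic steps earlier in the route, and the triol 19 allows an enzyme to choose the aliphatic hydroxyl group over the two phenols. The forward reaction is an irreversible lipase-catalysed acyl transfer from the enol ester 20.

**19 ⇒ 18.** The CH2OH group is traced back to the carboxyl group of acid 18. The carboxyl group is what remains of the malonate and is also the handle for resolution. The reduction is placed after the saturation of the alkene for two reasons: the hydride reagent that is selective for acids would also hydroborate an alkene, and a hydroxymethyl group next to the alkene could anchor the substrate to the hydrogenation catalyst and reverse the facial selectivity.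

**18 ⇒ 17.** The C4–H bond and one benzylic C–H bond are removed, giving the exocyclic benzylidene of 17; the two phenols are masked as benzyl ethers. The forward hydrogenation must add to the face opposite the C3 carboxyl group, which places the new benzyl group cis to it (the kinetic 3,4-cis relation) and trans to the C2 aryl group. The benzyl ethers are chosen because they fall in the same operation.

**17 ⇒ 16 ⇒ 14 + 15.** The ring-forming step cannot fix the absolute configuration, so the enantiomers are separated at the first carboxylic acid of the sequence. The racemic trans acid 14 is resolved as its crystalline salt 16 with amine 15, and the free acid 17 is recovered from the salt. Placing the resolution here means that only one enantiomer is carried through the last three steps.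

**14 ⇒ 12 (through 13).** The acid comes from the methyl ester 12 by hydrolysis; the carboxylate 13 is the form in the flask before acidification.

**12 ⇒ 10 (through 11).** The C3–H bond of 12 replaces one of the two ester groups of 10. Removing the surplus ester creates the C3 stereocentre. The forward step has to end at the 2,3-trans ester by equilibration of the cis epimer 11 through the C3 enolate, without moving the benzylidene double bond into the ring. Methyl esters are chosen over ethyl esters so that the nucleophilic demethylation runs at a lower temperature and the equilibration can use the matching alkoxide.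

**10 ⇒ 3 + 7 + 6 (through 8 and 9).** This is the key disconnection. Three bonds are cut: O1–C2, C3–C4 and the bond from the exocyclic carbon to its aryl group. The cut is made here because these three bonds surround the malonate carbon and fall apart into three simple, achiral compounds: the acceptor 3, the alcohol 7 and the iodide 6. The forward reaction has to add the alkoxide 8 to 3, carry the adduct 9 into a 5-exo-dig ring closure on the metal-activated alkyne and end with aryl transfer from the metal. One flask gives the ring, all heavy atoms of the skeleton and the C2 stereocentre (as the racemate).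

**3 ⇒ 1 + 2 and 6 ⇒ 4 + 5.** The arylidene C=C bond of 3 is a condensation of the commercial aldehyde 1 with the malonate 2. The aryl iodide 6 is the benzyl ether of the commercial phenol 4, made with the halide 5. Both steps are routine, so the risk of the route is concentrated in the annulation.

## Alternatives that were turned down

**Alternative 1:** The C3–carboxyl and C4–benzylic bonds are both cut, leading back to a 2-aryl-2,5-dihydrofuran A2 and an arylketene A4 generated from the arylacetyl chloride A3. In the forward direction A4 would add across the ring alkene of A2 under Lewis-acid promotion to give the cis-fused cyclobutanone A1; later cleavage of its C(=O)–CH(aryl) bond would reveal the C3 carboxyl and the C4 benzyl group.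

- For it: the cis ring fusion fixes the 3,4-cis relation by construction, and approach anti to the C2 aryl group gives 2,3-trans. A2 is the product of a catalytic asymmetric Heck arylation, so no resolution is needed. On stereocontrol, both absolute and relative, this alternative is stronger than the chosen route.
- Against it: the two alkene carbons of A2 are electronically almost equal, and the carbonyl carbon of A4 would have to bond to the more crowded one, next to C2. Arylketenes dimerise readily. The Lewis acid needed for an unactivated alkene would ionise the C2–O bond of A2, which is benzylic, allylic and para-oxygenated, so racemisation or ring opening is expected. The four-membered ring must then be opened regioselectively.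
- Comparison: the chosen strategy gives up stereochemical economy (racemate, resolution, a separate step for C4). In return it assembles the whole skeleton with unambiguous regiochemistry in one step of a known type from three simple compounds.

**Alternative 2:** C2 is treated as a one-carbon unit. The C2–C3 and O1–C2 bonds are cut, leading to the ylide of the chiral benzylsulfonium salt A6 (the enantiomer that would give the drawn configuration of A5) and the conjugated aldehyde ester A7. In the forward direction the ylide would add through carbon to the alkene carbon β to the aldehyde, and the aldehyde enolate oxygen would displace the sulfide to close the 2,3-dihydrofuran A5.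

- For it: it is convergent, the C2-symmetric sulfide could in principle set the absolute configuration at C2, and A5 is only a hydrogenation, a reduction and the end-game away from 21. On step count and on the design of asymmetric induction it is stronger.
- Against it: semi-stabilised benzylides normally attack an aldehyde carbonyl (epoxide), or after conjugate addition close through carbon (cyclopropane). Closure through oxygen is typical only of more delocalised enolates. A7 has two electrophilic alkene positions and acidic benzylic hydrogens. In A5 the C3–H is α to the ester and allylic to the enol ether, so it is epimerisable and prone to aromatisation to a furan.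
- Comparison: the chosen strategy uses a malonate carbanion whose site of reaction is not in doubt, and pays for this with the removal of the second ester and the resolution.

**Alternative 3:** The C3–C4 bond and the benzylic carbon–aryl bond are cut, leading to the α-bromo ester A9, which carries an allyl ether on the benzylic carbon, and the arylzinc bromide A10. In the forward direction a nickel catalyst with a tridentate nitrogen ligand would generate the C3 radical, which cyclises 5-exo onto the allyl group; the exocyclic CH2 radical would then be coupled with A10 to give A8.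

- For it: A8 already has the full stereotriad and oxidation pattern, so only ester reduction, debenzylation and acylation remain. The chair-like transition state of the radical cyclisation predicts the 2,4-trans and 3,4-cis relations that are needed. On steps after the key step, and on avoiding a separate C4-setting step, it is stronger.
- Against it: A9 must be made enantiopure at the benzylic carbon, which adds steps before the key step. The ester-substituted radical is planar and delocalised, so the 3,4-cis preference is weak. Direct nickel-catalysed α-arylation of the bromo ester by A10 before cyclisation is a fast known pathway. β-Elimination of the allyloxy group from any enolate-like intermediate would give a cinnamate.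
- Comparison: the chosen strategy puts its main risk into a step with close precedent and uses cheaper, achiral precursors; it needs more adjustments after the ring is formed.

Key step: step 3

## Steps

Step 1
Reactants: 1 4-(benzyloxy)-3-methoxybenzaldehyde; 2 dimethyl malonate
Product: 3 dimethyl 2-[4-(benzyloxy)-3-methoxybenzylidene]propanedioate
Conditions: piperidine (0.1 equiv), AcOH (0.1 equiv), toluene, reflux, Dean–Stark
Reagents that add atoms: none
Why: Knoevenagel condensation; the malonate adds to the aldehyde through the iminium ion and azeotropic removal of water drives the dehydration to the arylidenemalonate, which has no stereochemical element.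

Step 2
Reactants: 4 4-iodo-2-methoxyphenol; 5 benzyl bromide
Product: 6 1-(benzyloxy)-4-iodo-2-methoxybenzene
Conditions: K2CO3, DMF, rt
Reagents that add atoms: none
Why: Williamson ether synthesis; the phenoxide is alkylated at oxygen by the benzylic halide in an SN2 reaction, and the aryl iodide is inert under these conditions.

Step 3
Reactants: 7 prop-2-yn-1-ol; 3 dimethyl 2-[4-(benzyloxy)-3-methoxybenzylidene]propanedioate; 6 1-(benzyloxy)-4-iodo-2-methoxybenzene
Product: 10 dimethyl rac-(4Z)-2-[4-(benzyloxy)-3-methoxyphenyl]-4-[4-(benzyloxy)-3-methoxybenzylidene]tetrahydrofuran-3,3-dicarboxylate, via potassium prop-2-yn-1-olate 8 (not isolated), via potassium malonate adduct 9 (not isolated)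
Conditions: 7 (1.2 equiv), KOt-Bu (1.1 equiv), THF, 0 °C; then 3 (1.0 equiv); then 6 (1.1 equiv), PdCl2(PPh3)2 (5 mol%), n-BuLi (10 mol%), DMSO–THF, rt to 50 °C
Reagents that add atoms: none
Why: Deprotonation of 7 gives the alkoxide 8, which adds reversibly to the electron-poor alkene of 3 (oxa-Michael addition, O1–C2) to give the malonate anion 9. Zerovalent palladium, made in the flask from PdCl2(PPh3)2 and n-BuLi, inserts into the C–I bond of 6; the divalent arylpalladium iodide binds the alkyne of 9, and the malonate carbon attacks the internal alkyne carbon from the side opposite the metal in a 5-exo-dig closure (C3–C4), the only ring formed. Reductive elimination from the alkenyl(aryl)palladium joins the exocyclic carbon to the aryl group and returns zerovalent palladium. Anti addition followed by reductive elimination with retention places the new aryl group trans to C3 and cis to C5, which is the (Z)-olefin. The closest known reaction type is the palladium-mediated three-component coupling of propargyl alkoxides, alkylidene- or arylidenemalonates and aryl halides to 4-arylidenetetrahydrofuran-3,3-dicarboxylates. C2 is the only new stereocentre; it is set in the achiral, reversible oxa-Michael addition with no controlling element, so 10 forms as the racemate and the absolute configuration is dealt with in steps 6 and 7. The step needs alkyne activation to win over direct arylation of the malonate or of the alkyne C–H bond; the absence of copper, the soft and hindered malonate anion, the five-membered transition state and the use of an iodide (fast oxidative addition of the electron-rich arene) should secure this.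

Step 4
Reactants: 10 dimethyl rac-(4Z)-2-[4-(benzyloxy)-3-methoxyphenyl]-4-[4-(benzyloxy)-3-methoxybenzylidene]tetrahydrofuran-3,3-dicarboxylate
Product: 12 methyl rac-(2S,3S,4Z)-2-[4-(benzyloxy)-3-methoxyphenyl]-4-[4-(benzyloxy)-3-methoxybenzylidene]tetrahydrofuran-3-carboxylate (2,3-trans), via cis-epimer 11 (not isolated)
Conditions: LiCl (3 equiv), H2O (2 equiv), DMSO, 135 °C; crude product then NaOMe (0.2 equiv), MeOH–THF, 0 °C to rt
Reagents that add atoms: none
Why: Krapcho dealkoxycarbonylation: chloride demethylates one ester (SN2 at the methyl group), the carboxylate loses CO2, and the ester dienolate is protonated at C3, the kinetically preferred α-position, which keeps the benzylidene exocyclic. Catalytic methoxide then equilibrates C3 through the same enolate to the 2,3-trans ester, in which the ester avoids the C2 aryl group; methyl esters allow a lower temperature and exclude transesterification by methoxide.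

Step 5
Reactants: 12 methyl rac-(2S,3S,4Z)-2-[4-(benzyloxy)-3-methoxyphenyl]-4-[4-(benzyloxy)-3-methoxybenzylidene]tetrahydrofuran-3-carboxylate
Product: 14 rac-(2S,3S,4Z)-2-[4-(benzyloxy)-3-methoxyphenyl]-4-[4-(benzyloxy)-3-methoxybenzylidene]tetrahydrofuran-3-carboxylic acid, via lithium carboxylate 13 (not isolated)
Conditions: LiOH·H2O (3 equiv), THF–MeOH–H2O, 0 °C to rt; then 1 M HCl to pH 3, 0 °C
Reagents that add atoms: lithium hydroxide ([Li+].[OH-])
Why: Ester saponification by acyl–oxygen cleavage; hydroxide attack at the ester carbonyl should be faster than deprotonation at C3, and any epimerisation that does occur runs towards the wanted trans isomer, after which the carboxylate is no longer enolisable under the conditions.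

Step 6
Reactants: 14 rac-(2S,3S,4Z)-2-[4-(benzyloxy)-3-methoxyphenyl]-4-[4-(benzyloxy)-3-methoxybenzylidene]tetrahydrofuran-3-carboxylic acid; 15 1-phenylethylamine
Product: 16 1-phenylethylammonium (2S,3S,4Z)-2-[4-(benzyloxy)-3-methoxyphenyl]-4-[4-(benzyloxy)-3-methoxybenzylidene]tetrahydrofuran-3-carboxylate
Conditions: 15 (0.5 equiv, the enantiomer that gives the less soluble salt with the (2S,3S)-acid), EtOH–EtOAc, warm then slow cooling; recrystallisation to constant optical purity (chiral HPLC)
Reagents that add atoms: none
Why: Classical resolution through diastereomeric salts: the two salts of the racemic acid with one amine enantiomer differ in lattice energy and solubility, and half an equivalent of amine leaves the unwanted acid in solution. No stereocentre is formed; the (2S,3S) enantiomer is selected.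

Step 7
Reactants: 16 1-phenylethylammonium (2S,3S,4Z)-2-[4-(benzyloxy)-3-methoxyphenyl]-4-[4-(benzyloxy)-3-methoxybenzylidene]tetrahydrofuran-3-carboxylate
Product: 17 (2S,3S,4Z)-2-[4-(benzyloxy)-3-methoxyphenyl]-4-[4-(benzyloxy)-3-methoxybenzylidene]tetrahydrofuran-3-carboxylic acid
Conditions: 1 M HCl, EtOAc, 0 °C (partition)
Reagents that add atoms: none
Why: Proton transfer from the mineral acid frees the carboxylic acid into the organic phase and takes the amine into water as its hydrochloride; cold dilute acid and a short contact time spare the benzylic C2–O1 bond.

Step 8
Reactants: 17 (2S,3S,4Z)-2-[4-(benzyloxy)-3-methoxyphenyl]-4-[4-(benzyloxy)-3-methoxybenzylidene]tetrahydrofuran-3-carboxylic acid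
Product: 18 (2S,3S,4R)-2-(4-hydroxy-3-methoxyphenyl)-4-(4-hydroxy-3-methoxybenzyl)tetrahydrofuran-3-carboxylic acid
Conditions: H2 (1 atm), 10% Pd/C, EtOAc–THF, rt
Reagents that add atoms: none
Why: Heterogeneous hydrogenation: the alkene should be adsorbed on the face opposite the adjacent C3 carboxyl group, so that both hydrogens enter anti to it and the new benzyl group at C4 ends cis to the carboxyl group and trans to the C2 aryl group (4R); a carboxyl group, unlike a hydroxymethyl group, has little tendency to anchor the substrate to the metal, which is why the acid is hydrogenated before it is reduced. The two aryl benzyl ethers are cleaved by hydrogenolysis in the same operation, while the benzylic C2–O1 bond of the ring reacts far more slowly in a neutral solvent at 1 atm.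

Step 9
Reactants: 18 (2S,3S,4R)-2-(4-hydroxy-3-methoxyphenyl)-4-(4-hydroxy-3-methoxybenzyl)tetrahydrofuran-3-carboxylic acid
Product: 19 (+)-lariciresinol, 4-[(2S,3R,4R)-4-(4-hydroxy-3-methoxybenzyl)-3-(hydroxymethyl)tetrahydrofuran-2-yl]-2-methoxyphenol
Conditions: BH3·THF (5 equiv), THF, 0 °C to rt; then MeOH
Reagents that add atoms: none
Why: Borane reduces a carboxylic acid through its acyloxyborane faster than it affects ethers or arenes; the phenols only consume reagent as aryloxyboranes, which the methanol quench cleaves. No stereocentre is touched (the change from 3S to 3R is a change of CIP priority only).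

Step 10
Reactants: 19 (+)-lariciresinol; 20 vinyl stearate
Product: 21 [(2S,3R,4R)-2-(4-hydroxy-3-methoxyphenyl)-4-(4-hydroxy-3-methoxybenzyl)tetrahydrofuran-3-yl]methyl octadecanoate
Conditions: 20 (3 equiv), immobilised Candida antarctica lipase B (Novozym 435), 2-methylbutan-2-ol, 4 Å molecular sieves, 45 °C
Reagents that add atoms: none
Why: Lipase-catalysed transesterification with an enol ester: the acyl-enzyme is intercepted by the primary aliphatic hydroxyl group, phenols are not acceptors under these conditions, and tautomerisation of the released vinyl alcohol to acetaldehyde makes the acyl transfer irreversible.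

## Compound list

1 | 4-(benzyloxy)-3-methoxybenzaldehyde | COc1cc(C=O)ccc1OCc1ccccc1 | starting material
2 | dimethyl malonate | COC(=O)CC(=O)OC | starting material
3 | dimethyl 2-[4-(benzyloxy)-3-methoxybenzylidene]propanedioate | COC(=O)C(=Cc1ccc(OCc2ccccc2)c(OC)c1)C(=O)OC | intermediate
4 | 4-iodo-2-methoxyphenol | COc1cc(I)ccc1O | starting material
5 | benzyl bromide | BrCc1ccccc1 | starting material
6 | 1-(benzyloxy)-4-iodo-2-methoxybenzene | COc1cc(I)ccc1OCc1ccccc1 | intermediate
7 | prop-2-yn-1-ol | C#CCO | starting material
8 | potassium prop-2-yn-1-olate | [K+].[O-]CC#C | intermediate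
9 | potassium salt of dimethyl 2-{[4-(benzyloxy)-3-methoxyphenyl](prop-2-yn-1-yloxy)methyl}propanedioate, racemic | [K+].COC(=O)[C-](C(=O)OC)C(OCC#C)c1ccc(OCc2ccccc2)c(OC)c1 | intermediate
10 | dimethyl (4Z)-2-[4-(benzyloxy)-3-methoxyphenyl]-4-[4-(benzyloxy)-3-methoxybenzylidene]tetrahydrofuran-3,3-dicarboxylate, racemate, (2R) enantiomer drawn | COc1cc(/C=C2\CO[C@H](c3ccc(OCc4ccccc4)c(OC)c3)C2(C(=O)OC)C(=O)OC)ccc1OCc1ccccc1 | intermediate
11 | methyl (2S,3R,4Z)-2-[4-(benzyloxy)-3-methoxyphenyl]-4-[4-(benzyloxy)-3-methoxybenzylidene]tetrahydrofuran-3-carboxylate, 2,3-cis, racemate | COC(=O)[C@@H]1/C(=C/c2ccc(OCc3ccccc3)c(OC)c2)CO[C@@H]1c1ccc(OCc2ccccc2)c(OC)c1 | intermediate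
12 | methyl (2S,3S,4Z)-2-[4-(benzyloxy)-3-methoxyphenyl]-4-[4-(benzyloxy)-3-methoxybenzylidene]tetrahydrofuran-3-carboxylate, 2,3-trans, racemate | COC(=O)[C@H]1/C(=C/c2ccc(OCc3ccccc3)c(OC)c2)CO[C@@H]1c1ccc(OCc2ccccc2)c(OC)c1 | intermediate
13 | lithium (2S,3S,4Z)-2-[4-(benzyloxy)-3-methoxyphenyl]-4-[4-(benzyloxy)-3-methoxybenzylidene]tetrahydrofuran-3-carboxylate, racemate | [Li+].[O-]C(=O)[C@H]1/C(=C/c2ccc(OCc3ccccc3)c(OC)c2)CO[C@@H]1c1ccc(OCc2ccccc2)c(OC)c1 | intermediate
14 | (2S,3S,4Z)-2-[4-(benzyloxy)-3-methoxyphenyl]-4-[4-(benzyloxy)-3-methoxybenzylidene]tetrahydrofuran-3-carboxylic acid, racemate | OC(=O)[C@H]1/C(=C/c2ccc(OCc3ccccc3)c(OC)c2)CO[C@@H]1c1ccc(OCc2ccccc2)c(OC)c1 | intermediate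
15 | 1-phenylethylamine, single enantiomer, configuration of the amine not encoded in the SMILES of 15 or 16 | CC(N)c1ccccc1 | starting material
16 | 1-phenylethylammonium (2S,3S,4Z)-2-[4-(benzyloxy)-3-methoxyphenyl]-4-[4-(benzyloxy)-3-methoxybenzylidene]tetrahydrofuran-3-carboxylate | CC([NH3+])c1ccccc1.[O-]C(=O)[C@H]1/C(=C/c2ccc(OCc3ccccc3)c(OC)c2)CO[C@@H]1c1ccc(OCc2ccccc2)c(OC)c1 | intermediate
17 | (2S,3S,4Z)-2-[4-(benzyloxy)-3-methoxyphenyl]-4-[4-(benzyloxy)-3-methoxybenzylidene]tetrahydrofuran-3-carboxylic acid, single enantiomer | OC(=O)[C@H]1/C(=C/c2ccc(OCc3ccccc3)c(OC)c2)CO[C@@H]1c1ccc(OCc2ccccc2)c(OC)c1 | intermediate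
18 | (2S,3S,4R)-2-(4-hydroxy-3-methoxyphenyl)-4-(4-hydroxy-3-methoxybenzyl)tetrahydrofuran-3-carboxylic acid | OC(=O)[C@H]1[C@@H](Cc2ccc(O)c(OC)c2)CO[C@@H]1c1ccc(O)c(OC)c1 | intermediate
19 | (+)-lariciresinol, 4-[(2S,3R,4R)-4-(4-hydroxy-3-methoxybenzyl)-3-(hydroxymethyl)tetrahydrofuran-2-yl]-2-methoxyphenol | OC[C@H]1[C@@H](Cc2ccc(O)c(OC)c2)CO[C@@H]1c1ccc(O)c(OC)c1 | intermediate
20 | vinyl stearate (ethenyl octadecanoate) | CCCCCCCCCCCCCCCCCC(=O)OC=C | starting material
21 | [(2S,3R,4R)-2-(4-hydroxy-3-methoxyphenyl)-4-(4-hydroxy-3-methoxybenzyl)tetrahydrofuran-3-yl]methyl octadecanoate | CCCCCCCCCCCCCCCCCC(=O)OC[C@H]1[C@@H](Cc2ccc(O)c(OC)c2)CO[C@@H]1c1ccc(O)c(OC)c1 | target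

## Step count and the least certain steps

Total: 10 steps. Longest linear sequence: 9 steps (steps 1, 3, 4, 5, 6, 7, 8, 9, 10 from compound 1; the branch from compound 4 through step 2 is equally long).

**Step 3 (key step).** The three events have to mesh. Oxidative addition of the electron-rich iodide 6 is comparatively slow, and the electron-rich acceptor 3 holds the alkoxide less firmly than a simple benzylidenemalonate. Retro-addition can therefore release alkoxide for transesterification, the alkyne terminus can be arylated at C–H, or the malonate anion can be protonated without ring closure.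

Fallback, from 6 and 7, returning at 10: the aryl–alkyne bond is made first. Sonogashira coupling of 6 with 7 (PdCl2(PPh3)2, CuI, Et3N, THF, rt) should give 3-[4-(benzyloxy)-3-methoxyphenyl]prop-2-yn-1-ol F1. Conjugate addition of F1 to 3 and carbocyclisation of the zinc malonate onto the aryl alkyne (Zn(OTf)2, Et3N, toluene, 80 °C) then closes the same ring. Syn addition of the zinc enolate places the aryl group trans to C3, which is again the (Z)-olefin of 10. The olefin geometry is in any case erased in step 8.

**Step 4.** The exocyclic double bond may migrate into the ring, into conjugation with the ester, by γ-protonation of the dienolate. This can happen in the hot, weakly basic dealkoxycarbonylation medium or during the methoxide equilibration. Epimerisation at C3 may also stay incomplete.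

Fallback, from 10, returning at 12: mono-saponification (KOH, 1.1 equiv, MeOH–H2O, rt; cold dilute HCl) should give 2-[4-(benzyloxy)-3-methoxyphenyl]-4-[4-(benzyloxy)-3-methoxybenzylidene]-3-(methoxycarbonyl)tetrahydrofuran-3-carboxylic acid F2. Heating F2 in toluene at about 100 °C decarboxylates it through the neutral enol, so that C3 is protonated with no base present. A brief, monitored treatment with catalytic NaOMe in MeOH at 0 °C then converts the epimer mixture 11/12 into 12.

**Step 8.** Facial selectivity may be poor, because the C3 carboxyl group on one face and the more distant C2 aryl group on the other are both modest shields. Alkene migration on the metal before hydrogen delivery would erase the control. After the phenols are unmasked, hydrogenolysis of the benzylic C2–O1 bond becomes possible.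

Fallback, from 17, returning at 19 (18 is bypassed): the C3 substituent is made much larger and non-coordinating before hydrogenation. Reduction of 17 through the mixed anhydride (i-BuOCOCl, N-methylmorpholine, THF, −15 °C; then NaBH4, H2O) should give {(2S,3R,4Z)-2-[4-(benzyloxy)-3-methoxyphenyl]-4-[4-(benzyloxy)-3-methoxybenzylidene]tetrahydrofuran-3-yl}methanol F4 without touching the alkene. Silylation (t-BuPh2SiCl, imidazole, DMF) gives the tert-butyldiphenylsilyl ether F5. Hydrogenation (H2, 10% Pd/C, EtOAc) anti to the bulky silyloxymethyl group gives (2S,3R,4R)-3-{[tert-butyl(diphenyl)silyl]oxymethyl}-2-(4-hydroxy-3-methoxyphenyl)-4-(4-hydroxy-3-methoxybenzyl)tetrahydrofuran F6. Desilylation (Bu4NF, AcOH, THF) gives 19.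

**Step 6.** The diastereomeric salts may oil out or co-crystallise, so that no useful enrichment is reached.

Fallback, from 12, returning at 17 (14–16 are bypassed): the racemic ester 12 is separated by preparative chromatography on a chiral stationary phase (supercritical CO2–MeOH) to give methyl (2S,3S,4Z)-2-[4-(benzyloxy)-3-methoxyphenyl]-4-[4-(benzyloxy)-3-methoxybenzylidene]tetrahydrofuran-3-carboxylate F3 as a single enantiomer. F3 is saponified as in step 5 to give 17. The configuration is confirmed at 19 by comparison of the sign of rotation with natural (+)-lariciresinol.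

**Step 10.** Enzymatic acylation may be slow or incomplete, because the hydroxymethyl group sits between two substituted ring carbons and the substrate is a single enantiomer that the enzyme pocket may not fit well.

Fallback, from 19, returning at 21: exhaustive acylation (stearoyl chloride, 3.5 equiv, pyridine, DMAP, CH2Cl2) should give [(2S,3R,4R)-2-[3-methoxy-4-(octadecanoyloxy)phenyl]-4-[3-methoxy-4-(octadecanoyloxy)benzyl]tetrahydrofuran-3-yl]methyl octadecanoate F7. The two aryl esters, which are far more electrophilic than the alkyl ester, are then cleaved selectively by aminolysis (pyrrolidine, 2.2 equiv, CH2Cl2, 0 °C to rt) to leave 21.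

## Further compounds

F1 | step 3 | 3-[4-(benzyloxy)-3-methoxyphenyl]prop-2-yn-1-ol | COc1cc(C#CCO)ccc1OCc1ccccc1
F2 | step 4 | 2-[4-(benzyloxy)-3-methoxyphenyl]-4-[4-(benzyloxy)-3-methoxybenzylidene]-3-(methoxycarbonyl)tetrahydrofuran-3-carboxylic acid, (4Z), racemic, configuration at C3 not assigned | OC(=O)C1(C(=O)OC)/C(=C/c2ccc(OCc3ccccc3)c(OC)c2)CO[C@@H]1c1ccc(OCc2ccccc2)c(OC)c1
F3 | step 6 | methyl (2S,3S,4Z)-2-[4-(benzyloxy)-3-methoxyphenyl]-4-[4-(benzyloxy)-3-methoxybenzylidene]tetrahydrofuran-3-carboxylate, single enantiomer | COC(=O)[C@H]1/C(=C/c2ccc(OCc3ccccc3)c(OC)c2)CO[C@@H]1c1ccc(OCc2ccccc2)c(OC)c1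
F4 | step 8 | {(2S,3R,4Z)-2-[4-(benzyloxy)-3-methoxyphenyl]-4-[4-(benzyloxy)-3-methoxybenzylidene]tetrahydrofuran-3-yl}methanol | OC[C@H]1/C(=C/c2ccc(OCc3ccccc3)c(OC)c2)CO[C@@H]1c1ccc(OCc2ccccc2)c(OC)c1
F5 | step 8 | tert-butyl{[(2S,3R,4Z)-2-[4-(benzyloxy)-3-methoxyphenyl]-4-[4-(benzyloxy)-3-methoxybenzylidene]tetrahydrofuran-3-yl]methoxy}diphenylsilane | CC(C)(C)[Si](c1ccccc1)(c1ccccc1)OC[C@H]1/C(=C/c2ccc(OCc3ccccc3)c(OC)c2)CO[C@@H]1c1ccc(OCc2ccccc2)c(OC)c1
F6 | step 8 | (2S,3R,4R)-3-{[tert-butyl(diphenyl)silyl]oxymethyl}-2-(4-hydroxy-3-methoxyphenyl)-4-(4-hydroxy-3-methoxybenzyl)tetrahydrofuran | CC(C)(C)[Si](c1ccccc1)(c1ccccc1)OC[C@H]1[C@@H](Cc2ccc(O)c(OC)c2)CO[C@@H]1c1ccc(O)c(OC)c1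
F7 | step 10 | [(2S,3R,4R)-2-[3-methoxy-4-(octadecanoyloxy)phenyl]-4-[3-methoxy-4-(octadecanoyloxy)benzyl]tetrahydrofuran-3-yl]methyl octadecanoate | CCCCCCCCCCCCCCCCCC(=O)OC[C@H]1[C@@H](Cc2ccc(OC(=O)CCCCCCCCCCCCCCCCC)c(OC)c2)CO[C@@H]1c1ccc(OC(=O)CCCCCCCCCCCCCCCCC)c(OC)c1
A1 | alternative 1 | 4,7-bis[4-(benzyloxy)-3-methoxyphenyl]-3-oxabicyclo[3.2.0]heptan-6-one, cis-fused, 4-aryl exo, C7 unassigned | O=C2[C@H]1[C@@H](C2c3ccc(OCc4ccccc4)c(OC)c3)CO[C@@H]1c1ccc(OCc2ccccc2)c(OC)c1
A2 | alternative 1 | (2S)-2-[4-(benzyloxy)-3-methoxyphenyl]-2,5-dihydrofuran | COc1cc([C@@H]2C=CCO2)ccc1OCc1ccccc1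
A3 | alternative 1 | [4-(benzyloxy)-3-methoxyphenyl]acetyl chloride | COc1cc(CC(Cl)=O)ccc1OCc1ccccc1
A4 | alternative 1 | [4-(benzyloxy)-3-methoxyphenyl]ketene | COc1cc(C=C=O)ccc1OCc1ccccc1
A5 | alternative 2 | methyl 2-[4-(benzyloxy)-3-methoxyphenyl]-4-[4-(benzyloxy)-3-methoxybenzyl]-2,3-dihydrofuran-3-carboxylate, 2,3-trans | COC(=O)[C@H]1C(Cc2ccc(OCc3ccccc3)c(OC)c2)=CO[C@@H]1c1ccc(OCc2ccccc2)c(OC)c1
A6 | alternative 2 | 1-[4-(benzyloxy)-3-methoxybenzyl]-2,5-dimethylthiolan-1-ium trifluoromethanesulfonate, 2,5-trans, single enantiomer, configuration not encoded in the SMILES | CC1CCC(C)[S+]1Cc1ccc(OCc2ccccc2)c(OC)c1.[O-]S(=O)(=O)C(F)(F)F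
A7 | alternative 2 | methyl 4-[4-(benzyloxy)-3-methoxyphenyl]-3-formylbut-2-enoate, geometry not specified | COC(=O)C=C(C=O)Cc1ccc(OCc2ccccc2)c(OC)c1
A8 | alternative 3 | methyl 2-[4-(benzyloxy)-3-methoxyphenyl]-4-[4-(benzyloxy)-3-methoxybenzyl]tetrahydrofuran-3-carboxylate, 2,3-trans-3,4-cis | COC(=O)[C@H]1[C@@H](Cc2ccc(OCc3ccccc3)c(OC)c2)CO[C@@H]1c1ccc(OCc2ccccc2)c(OC)c1
A9 | alternative 3 | methyl (3R)-3-(allyloxy)-3-[4-(benzyloxy)-3-methoxyphenyl]-2-bromopropanoate, mixture at C2 | COC(=O)C(Br)[C@H](OCC=C)c1ccc(OCc2ccccc2)c(OC)c1
A10 | alternative 3 | [4-(benzyloxy)-3-methoxyphenyl]zinc bromide | COc1cc([Zn]Br)ccc1OCc1ccccc1
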